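## Retrosynthetic overview

1. Target 15 ⇒ aromatic acylphloroglucinol 13 + prenyl acetate 14: the quaternary ring carbon is made last by dearomative C‑prenyl transfer, as in the plant.
2. 13 ⇒ acylphloroglucinol 10 + cyclopentane aldehyde 6: the ArCH2–C2' bond comes from reductive alkylation through an ortho‑quinone methide.
3. 6 ⇒ open‑chain aldehyde 5, made from (R)‑linalool 1: C2'–C6' closure of the linalyl‑type C10 chain with loss of a terminal‑methyl proton. This is the presumed biosynthetic ene‑type closure that leaves the C3' carbinol and the isopropenyl group; here it is run as a catalytic one‑electron (SOMO) homo‑ene cyclisation on the free chain, because the polyphenol would not survive the oxidant.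
4. Ring order: ring A (six‑membered) is bought as 2‑methylphloroglucinol 8 and acylated; ring B (cyclopentane) is the only ring formed (step 4); ring A is dearomatised last (step 7).
5. Stereocentres: C3' from 1; C2' and C6' from the catalyst in step 4; the acyl centre from acid 7; the quaternary ring carbon from the ligand in step 7.

Assumption: the C10 unit is numbered C1' (the ArCH2 carbon) to C8' as in a geranyl chain; the Trost ligand is taken as whichever enantiomer gives the (R) quaternary carbon as drawn, and the sense is checked in a pilot run.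

## Route

Step 1
Reactants: 1 (R)‑linalool, (3R)‑3,7‑dimethylocta‑1,6‑dien‑3‑ol
Product: 2 (3R)‑3,7‑dimethyl‑3‑(triethylsilyloxy)octa‑1,6‑diene
Conditions: TESOTf (1.3 equiv), 2,6‑lutidine (2 equiv), CH2Cl2, −78 → 0 °C
Reagents that add atoms: triethylsilyl trifluoromethanesulfonate, CC[Si](CC)(CC)OS(=O)(=O)C(F)(F)F
Why: Silyl triflate with a hindered pyridine base silylates the tertiary alcohol (silyl ether protection) without touching the C3' centre, which blocks β‑elimination and retro‑aldol cleavage at the later aldehyde stage.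

Step 2
Reactants: 2 (3R)‑3,7‑dimethyl‑3‑(triethylsilyloxy)octa‑1,6‑diene
Product: 4 (3R)‑3,7‑dimethyl‑3‑(triethylsilyloxy)oct‑6‑en‑1‑ol, via B‑alkyl‑9‑BBN adduct 3 (not isolated)
Conditions: 9‑BBN (1.5 equiv), THF, 0 → 50 °C; then NaOH (3 M aq.), H2O2 (30%), 0 °C → rt
Reagents that add atoms: hydrogen peroxide, OO
Why: Hydroboration–oxidation with 9‑BBN is anti‑Markovnikov at the monosubstituted vinyl group and far slower at the trisubstituted olefin, and the C–B bond is oxidised with retention, so only the primary alcohol forms and C3' is untouched.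

Step 3
Reactants: 4 (3R)‑3,7‑dimethyl‑3‑(triethylsilyloxy)oct‑6‑en‑1‑ol
Product: 5 (3R)‑3,7‑dimethyl‑3‑(triethylsilyloxy)oct‑6‑enal
Conditions: Dess–Martin periodinane (1.3 equiv), CH2Cl2, 0 °C → rt
Reagents that add atoms: none
Why: Dess–Martin oxidation stops at the aldehyde under near‑neutral conditions, so the silyl ether, the olefin and the β‑oxygenated centre are not disturbed.

Step 4
Reactants: 5 (3R)‑3,7‑dimethyl‑3‑(triethylsilyloxy)oct‑6‑enal
Product: 6 (1S,2R,5R)‑2‑methyl‑5‑(prop‑1‑en‑2‑yl)‑2‑(triethylsilyloxy)cyclopentane‑1‑carbaldehyde (CHO cis to OSiEt3, trans to isopropenyl)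
Conditions: (2S,5S)‑5‑benzyl‑2‑tert‑butyl‑3‑methylimidazolidin‑4‑one·TFA (20 mol%), [Fe(phen)3](SbF6)3 (2.5 equiv, trivalent iron), Na2HPO4 (2.5 equiv), DME, −30 °C, 24 h
Reagents that add atoms: none
Why: Organo‑SOMO catalysis (one‑electron oxidation of the catalyst‑bound enamine) gives a radical cation at C2' that closes 5‑exo onto C6'; the tertiary radical is oxidised to the cation and loses a methyl proton to give the isopropenyl group (homo‑ene cyclisation). The benzyl group of the catalyst shields one enamine face so C2' forms S, the chair‑like transition state places the iminium and CMe2 arms trans so C6' forms R, C3' is already R from 1, and C2' in 6 is also the thermodynamic (all‑trans carbon substituents) epimer.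

Step 5
Reactants: 7 (S)‑2‑methylbutanoic acid; 8 2‑methylphloroglucinol (2‑methylbenzene‑1,3,5‑triol)
Product: 10 (2S)‑2‑methyl‑1‑(2,4,6‑trihydroxy‑3‑methylphenyl)butan‑1‑one, via (S)‑2‑methylbutanoyl chloride 9 (not isolated)
Conditions: (COCl)2, DMF (cat.), CH2Cl2, 0 °C → rt; then 8, AlCl3 (3.5 equiv), PhNO2/CH2Cl2, 0 °C → rt; aq. HCl work‑up
Reagents that add atoms: none
Why: Friedel–Crafts C‑acylation of the very electron‑rich arene occurs at one of its two equivalent free positions, and keeping the reaction at or below room temperature limits enolisation of the acyl chloride so the (S) centre is carried through.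

Step 6
Reactants: 10 (2S)‑2‑methyl‑1‑(2,4,6‑trihydroxy‑3‑methylphenyl)butan‑1‑one; 6 (1S,2R,5R)‑2‑methyl‑5‑(prop‑1‑en‑2‑yl)‑2‑(triethylsilyloxy)cyclopentane‑1‑carbaldehyde
Product: 13 (2S)‑1‑(2,4,6‑trihydroxy‑3‑{[(1S,2R,5R)‑2‑hydroxy‑2‑methyl‑5‑(prop‑1‑en‑2‑yl)cyclopentyl]methyl}‑5‑methylphenyl)‑2‑methylbutan‑1‑one, via ortho‑quinone methide 11 (not isolated), via triethylsilyl ether 12 (not isolated)
Conditions: L‑proline (20 mol%), Hantzsch ester (1.3 equiv), EtOH/CH2Cl2, 25 → 40 °C; then solvent swap, HF·pyridine, pyridine/THF, 0 °C → rt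
Reagents that add atoms: none
Why: Three‑component reductive alkylation: proline‑mediated Knoevenagel‑type condensation at the single free ring carbon gives ortho‑quinone methide 11, which takes a hydride at C1' from the Hantzsch ester faster than it can tautomerise. C2' stays in its thermodynamically preferred configuration, the trans isopropenyl group cannot reach the quinone methide, and fluoride then removes the silyl group.

Step 7
Reactants: 13 (2S)‑1‑(2,4,6‑trihydroxy‑3‑{[(1S,2R,5R)‑2‑hydroxy‑2‑methyl‑5‑(prop‑1‑en‑2‑yl)cyclopentyl]methyl}‑5‑methylphenyl)‑2‑methylbutan‑1‑one; 14 prenyl acetate (3‑methylbut‑2‑en‑1‑yl acetate)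
Product: 15 (6R)‑3,5‑dihydroxy‑4‑{[(1S,2R,5R)‑2‑hydroxy‑2‑methyl‑5‑(prop‑1‑en‑2‑yl)cyclopentyl]methyl}‑6‑methyl‑2‑[(2S)‑2‑methylbutanoyl]‑6‑(3‑methylbut‑2‑en‑1‑yl)cyclohexa‑2,4‑dien‑1‑one (target)
Conditions: Pd2(dba)3·CHCl3 (2.5 mol%, zerovalent palladium), DACH‑phenyl Trost ligand (7.5 mol%; the enantiomer that gives (6R)‑15), Et3N (1.2 equiv), CH2Cl2, 0 °C → rt
Reagents that add atoms: none
Why: Proposed new method: a Tsuji–Trost allylic alkylation in which the ambident phenolate of 13 attacks the unsubstituted terminus of the π‑prenyl palladium complex through carbon; O‑prenyl ethers re‑ionise under the catalyst so the C‑alkylated, dearomatised triketone accumulates, the methyl‑bearing carbon reacts in preference to the much more hindered carbon carrying the cyclopentylmethyl arm, and the chiral pocket of the ligand selects the face and so the (R) quaternary centre. The closest known chemistry is palladium‑catalysed asymmetric allylic dearomatisation of phenols and naphthols and the racemic palladium C‑allylation of phloroglucinols.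

## Compound list

1 | (R)‑linalool, (3R)‑3,7‑dimethylocta‑1,6‑dien‑3‑ol | CC(C)=CCC[C@@](C)(O)C=C | starting material
2 | (3R)‑3,7‑dimethyl‑3‑(triethylsilyloxy)octa‑1,6‑diene | CC(C)=CCC[C@@](C)(O[Si](CC)(CC)CC)C=C | intermediate
3 | 9‑[(3S)‑3,7‑dimethyl‑3‑(triethylsilyloxy)oct‑6‑en‑1‑yl]‑9‑borabicyclo[3.3.1]nonane (geometry at C3 as in 2; the descriptor changes only because boron ranks below carbon) | CC(C)=CCC[C@@](C)(O[Si](CC)(CC)CC)CCB1C2CCCC1CCC2 | intermediate
4 | (3R)‑3,7‑dimethyl‑3‑(triethylsilyloxy)oct‑6‑en‑1‑ol | CC(C)=CCC[C@@](C)(O[Si](CC)(CC)CC)CCO | intermediate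
5 | (3R)‑3,7‑dimethyl‑3‑(triethylsilyloxy)oct‑6‑enal | CC(C)=CCC[C@@](C)(O[Si](CC)(CC)CC)CC=O | intermediate
6 | (1S,2R,5R)‑2‑methyl‑5‑(prop‑1‑en‑2‑yl)‑2‑(triethylsilyloxy)cyclopentane‑1‑carbaldehyde | C=C(C)[C@@H]1CC[C@@](C)(O[Si](CC)(CC)CC)[C@H]1C=O | intermediate
7 | (S)‑2‑methylbutanoic acid | CC[C@H](C)C(=O)O | starting material
8 | 2‑methylphloroglucinol (2‑methylbenzene‑1,3,5‑triol) | Cc1c(O)cc(O)cc1O | starting material
9 | (S)‑2‑methylbutanoyl chloride | CC[C@H](C)C(=O)Cl | intermediate
10 | (2S)‑2‑methyl‑1‑(2,4,6‑trihydroxy‑3‑methylphenyl)butan‑1‑one | Cc1c(O)cc(O)c(C(=O)[C@@H](C)CC)c1O | intermediate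
11 | ortho‑quinone methide from 10 and 6: the ring carbon that was free in 10 carries an exocyclic C=CH bond to the cyclopentane C1 (cyclopentane configuration as in 6, silyl ether retained) | C=C(C)[C@@H]1CC[C@@](C)(O[Si](CC)(CC)CC)[C@H]1C=C1C(=O)C(C)=C(O)C(C(=O)[C@@H](C)CC)=C1O | intermediate
12 | triethylsilyl ether of 13 at the tertiary cyclopentanol | C=C(C)[C@@H]1CC[C@@](C)(O[Si](CC)(CC)CC)[C@H]1Cc1c(O)c(C)c(O)c(C(=O)[C@@H](C)CC)c1O | intermediate
13 | (2S)‑1‑(2,4,6‑trihydroxy‑3‑{[(1S,2R,5R)‑2‑hydroxy‑2‑methyl‑5‑(prop‑1‑en‑2‑yl)cyclopentyl]methyl}‑5‑methylphenyl)‑2‑methylbutan‑1‑one | C=C(C)[C@@H]1CC[C@@](C)(O)[C@H]1Cc1c(O)c(C)c(O)c(C(=O)[C@@H](C)CC)c1O | intermediate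
14 | prenyl acetate (3‑methylbut‑2‑en‑1‑yl acetate) | CC(C)=CCOC(C)=O | starting material
15 | (6R)‑3,5‑dihydroxy‑4‑{[(1S,2R,5R)‑2‑hydroxy‑2‑methyl‑5‑(prop‑1‑en‑2‑yl)cyclopentyl]methyl}‑6‑methyl‑2‑[(2S)‑2‑methylbutanoyl]‑6‑(3‑methylbut‑2‑en‑1‑yl)cyclohexa‑2,4‑dien‑1‑one | C=C(C)[C@@H]1CC[C@@](C)(O)[C@H]1CC1=C(O)[C@@](C)(CC=C(C)C)C(=O)C(C(=O)[C@@H](C)CC)=C1O | target

## Step count and risk

Total step count: 7. Longest linear sequence: 6 (steps 1, 2, 3, 4, 6, 7); step 5 is the convergent branch.

The three steps most likely to fail: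

Step 4. The α‑carbon sits next to a fully substituted silyloxy carbon, so enamine formation may be slow, the substrate's own bias may oppose the catalyst, and the cation may give some isopropylidene isomer. The fallback sets out from 5 and replaces the one‑electron organocatalytic closure by a halogen‑based radical closure. Compound 5 is brominated at C2' (NBS, cat. DL‑proline, CH2Cl2, 0 °C) to (3R)‑2‑bromo‑3,7‑dimethyl‑3‑(triethylsilyloxy)oct‑6‑enal F1. F1 is cyclised under blue light with Co(dmgH)2(py)Cl (10 mol%, trivalent cobalt precatalyst) and iPr2NEt in MeCN. The α‑formyl radical closes 5‑exo onto C6' and the tertiary radical is dehydrogenated by the divalent cobalt species to the isopropenyl group. DBU then equilibrates C2' to the all‑trans aldehyde, and the route is rejoined at 6. In this variant C6' is controlled only by the C3' centre, so diastereomers may have to be separated.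

Step 6. The aldehyde is α‑branched and flanked by a quaternary centre, so condensation may be slow, and the quinone methide may tautomerise to a styrene before it is reduced. The fallback sets out from 6 and 10 and makes the same bond by C(sp2)–C(sp3) cross‑electrophile coupling. Compound 6 is reduced (NaBH4, MeOH, 0 °C) to [(1R,2R,5R)‑2‑methyl‑5‑(prop‑1‑en‑2‑yl)‑2‑(triethylsilyloxy)cyclopentyl]methanol F2. F2 is converted (PPh3, I2, imidazole, CH2Cl2) into triethyl{[(1R,2S,3R)‑2‑(iodomethyl)‑1‑methyl‑3‑(prop‑1‑en‑2‑yl)cyclopentyl]oxy}silane F3. Compound 10 is iodinated at its free position (NIS, MeCN, 0 °C) to (2S)‑1‑(2,4,6‑trihydroxy‑3‑iodo‑5‑methylphenyl)‑2‑methylbutan‑1‑one F4. Reductive coupling of F3 and F4 (NiI2, 4,4'‑di‑tert‑butyl‑2,2'‑bipyridine, Zn, NaI, DMA, 60 °C) gives silyl ether 12, where the route is rejoined; HF·pyridine then gives 13 as in step 6.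

Step 7. Site selectivity (methyl‑bearing carbon against the other substituted carbon and oxygen), linear against branched prenyl, and above all facial control at a centre remote from every existing stereocentre are unproven. The fallback sets out from 13 and makes the carbon–carbon bond inside an ion pair. The hydroxyl para to the ketone, the one not hydrogen‑bonded to it, is acylated with prenyl 1H‑imidazole‑1‑carboxylate (from prenol and carbonyldiimidazole; Et3N, CH2Cl2, 0 °C). This gives 3,5‑dihydroxy‑2‑{[(1S,2R,5R)‑2‑hydroxy‑2‑methyl‑5‑(prop‑1‑en‑2‑yl)cyclopentyl]methyl}‑6‑methyl‑4‑[(2S)‑2‑methylbutanoyl]phenyl 3‑methylbut‑2‑en‑1‑yl carbonate F5. Palladium‑catalysed decarboxylative asymmetric allylic alkylation of F5 (Pd2(dba)3, tBu‑PHOX or the Trost ligand, in either case of the handedness that gives the (R) quaternary carbon, toluene, rt) releases CO2 and joins the phenolate and the π‑prenyl cation at the adjacent methyl‑bearing carbon, rejoining the route at 15. If selectivity is still incomplete, the two epimers at the quaternary carbon are separated by preparative HPLC.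

## Further compounds

F1 | step 4 | (3R)‑2‑bromo‑3,7‑dimethyl‑3‑(triethylsilyloxy)oct‑6‑enal (mixture of C2 epimers) | CC(C)=CCC[C@@](C)(O[Si](CC)(CC)CC)C(Br)C=O
F2 | step 6 | [(1R,2R,5R)‑2‑methyl‑5‑(prop‑1‑en‑2‑yl)‑2‑(triethylsilyloxy)cyclopentyl]methanol | C=C(C)[C@@H]1CC[C@@](C)(O[Si](CC)(CC)CC)[C@H]1CO
F3 | step 6 | triethyl{[(1R,2S,3R)‑2‑(iodomethyl)‑1‑methyl‑3‑(prop‑1‑en‑2‑yl)cyclopentyl]oxy}silane | C=C(C)[C@@H]1CC[C@@](C)(O[Si](CC)(CC)CC)[C@H]1CI
F4 | step 6 | (2S)‑1‑(2,4,6‑trihydroxy‑3‑iodo‑5‑methylphenyl)‑2‑methylbutan‑1‑one | Cc1c(O)c(I)c(O)c(C(=O)[C@@H](C)CC)c1O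
F5 | step 7 | 3,5‑dihydroxy‑2‑{[(1S,2R,5R)‑2‑hydroxy‑2‑methyl‑5‑(prop‑1‑en‑2‑yl)cyclopentyl]methyl}‑6‑methyl‑4‑[(2S)‑2‑methylbutanoyl]phenyl 3‑methylbut‑2‑en‑1‑yl carbonate | C=C(C)[C@@H]1CC[C@@](C)(O)[C@H]1Cc1c(O)c(C(=O)[C@@H](C)CC)c(O)c(C)c1OC(=O)OCC=C(C)C
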